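## Retrosynthetic overview

- The target (3R,7R) is cut at the C7–O ester bond: a vinylogous-acid quinone methide, (3R)-8-hydroxy-3,7-dimethyl-3,4-dihydroisochromen-6-one, receives an oleoyloxy group from a chiral diacyloxyiodoarene. This last step makes the ester and the C7 quaternary centre together.
- The quinone methide comes from 5-[(2R)-2-hydroxypropyl]-2-methylresorcinol and triethyl orthoformate (C1 inserted; O2–C1 and C1–C8a bonds formed).
- The resorcinol comes from the Grignard reagent of 5-bromo-2-methylresorcinol dimethyl ether and (R)-propylene oxide (C3 from the chiral pool), then O-demethylation.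
- The iodine reagent comes from a C2-symmetric lactamide iodoarene and oleic acid (oxidation, ligand exchange).
- Ring order: the benzene ring is bought, the pyran ring is closed in step 3, and the carbocycle is dearomatised to the dione last, in step 5.

Assumption: the C2-symmetric lactamide iodoarene is bought (otherwise two steps from 2-iodoresorcinol and a lactate ester), and its (R,R)-form is taken to give 7R; if the sense is opposite, the (S,S)-form is used with no other change.

## Route

Step 1
Reactants: 1 5-bromo-1,3-dimethoxy-2-methylbenzene; 2 (R)-propylene oxide [(2R)-2-methyloxirane]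
Product: 4 (2R)-1-(3,5-dimethoxy-4-methylphenyl)propan-2-ol, via aryl Grignard reagent 3 (not isolated)
Conditions: Mg turnings (1.3 equiv), LiCl, THF, 25–40 °C; then CuI (10 mol %), 2 (1.5 equiv), −30 → 0 °C; H2O/aq NH4Cl
Reagents that add atoms: magnesium, [Mg] (held only in intermediate 3; no atom of it stays in 4)
Why: Copper-catalysed Grignard ring-opening of a terminal epoxide is an SN2 attack at the CH2 carbon, so the epoxide stereocentre is untouched and C3 is carried over as R from the chiral pool.

Step 2
Reactants: 4 (2R)-1-(3,5-dimethoxy-4-methylphenyl)propan-2-ol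
Product: 5 5-[(2R)-2-hydroxypropyl]-2-methylbenzene-1,3-diol
Conditions: BBr3 (3.5 equiv), CH2Cl2, −78 → 0 °C; ice-water
Reagents that add atoms: none
Why: Lewis-acid aryl methyl ether cleavage (BBr3 demethylation) frees both phenols, while the secondary alcohol sits as a borate ester at or below 0 °C and returns on hydrolysis with its configuration unchanged.

Step 3
Reactants: 5 5-[(2R)-2-hydroxypropyl]-2-methylbenzene-1,3-diol
Product: 7 (3R)-8-hydroxy-3,7-dimethyl-3,4-dihydro-6H-isochromen-6-one (quinone methide), via 1-ethoxy acetal 6 (not isolated)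
Conditions: HC(OEt)3 (3 equiv), TFA (1.5 equiv), CH2Cl2, 0 °C → rt; evaporate, PhMe azeotrope, crystallise (EtOAc/hexane) under Ar, use at once
Reagents that add atoms: triethyl orthoformate, CCOC(OCC)OCC
Why: Formylative oxa-Pictet–Spengler cyclisation (the citrinin-type orthoformate ring closure) tethers the dialkoxycarbenium ion to the side-chain alcohol, attacks the ring position next to the chain (the two free positions are equivalent), and acetal 6 then loses ethanol to the stabilised quinone methide without touching C3.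

Step 4
Reactants: 8 (2R,2'R)-2,2'-[(2-iodo-1,3-phenylene)bis(oxy)]bis[N-(2,4,6-trimethylphenyl)propanamide]; 9 oleic acid [(9Z)-octadec-9-enoic acid]
Product: 11 {2,6-bis[(1R)-1-(mesitylcarbamoyl)ethoxy]phenyl}iodanediyl di[(9Z)-octadec-9-enoate], via iodane diacetate 10 (not isolated)
Conditions: AcOOH (32% in AcOH, 1.3 equiv), AcOH, 30 °C, dark; evaporate to dryness (peroxide test negative); then 9 (2.05 equiv), PhCl, 40 °C, 20 mbar, dark
Reagents that add atoms: peracetic acid, CC(=O)OO; acetic acid, CC(=O)O (both held only in intermediate 10; no atom of them stays in 11)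
Why: Peracid oxidation of an aryl iodide to its diacetoxyiodoarene and carboxylate ligand exchange driven by removal of acetic acid are standard for PhI(OAc)2-type reagents, and the peracid is removed before the alkene-bearing acid is added, so the Z-alkene is not epoxidised.

Step 5
Reactants: 7 (3R)-8-hydroxy-3,7-dimethyl-3,4-dihydro-6H-isochromen-6-one; 11 {2,6-bis[(1R)-1-(mesitylcarbamoyl)ethoxy]phenyl}iodanediyl di[(9Z)-octadec-9-enoate]
Product: 13 (3R,7R)-3,7-dimethyl-6,8-dioxo-3,4,7,8-tetrahydro-6H-isochromen-7-yl (9Z)-octadec-9-enoate (target), via enoloxy-iodane 12 (not isolated)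
Conditions: 11 (1.15 equiv), CH2Cl2, 4 Å MS, −40 → −20 °C, dark; silica chromatography (8 recovered)
Reagents that add atoms: none
Why: Proposed new method: the acidic 8-OH of vinylogous acid 7 displaces one oleate on trivalent iodine to give O-bound enolate 12, whose remaining oleate ligand is passed to one face of C7 inside the hydrogen-bonded C2-symmetric lactamide pocket as the iodoarene leaves (ligand coupling), so the C7–O ester bond and the 7R centre form together and any 7S leakage is a separable diastereomer because C3 is fixed; the closest known reaction types are the Wessely acetoxylation of phenols with Pb(OAc)4, the PhI(OAc)2 α-acetoxylation of 1,3-dicarbonyls and Kita-type dearomatising spirolactonisation with chiral iodoarenes, none of which transfers a fatty acyloxy ligand intermolecularly with reagent control.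

## Compound list

1 | 5-bromo-1,3-dimethoxy-2-methylbenzene | COc1cc(Br)cc(OC)c1C | starting material
2 | (R)-propylene oxide, (2R)-2-methyloxirane | C[C@@H]1CO1 | starting material
3 | (3,5-dimethoxy-4-methylphenyl)magnesium bromide | COc1cc([Mg]Br)cc(OC)c1C | intermediate (not isolated)
4 | (2R)-1-(3,5-dimethoxy-4-methylphenyl)propan-2-ol | COc1cc(C[C@@H](C)O)cc(OC)c1C | intermediate
5 | 5-[(2R)-2-hydroxypropyl]-2-methylbenzene-1,3-diol | Cc1c(O)cc(C[C@@H](C)O)cc1O | intermediate
6 | (3R)-1-ethoxy-3,7-dimethyl-3,4-dihydro-1H-isochromene-6,8-diol (both C1 epimers) | CCOC1O[C@H](C)Cc2cc(O)c(C)c(O)c21 | intermediate (not isolated)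
7 | (3R)-8-hydroxy-3,7-dimethyl-3,4-dihydro-6H-isochromen-6-one | CC1=C(O)C2=CO[C@H](C)CC2=CC1=O | intermediate
8 | (2R,2'R)-2,2'-[(2-iodo-1,3-phenylene)bis(oxy)]bis[N-(2,4,6-trimethylphenyl)propanamide] | Ic1c(O[C@H](C)C(=O)Nc2c(C)cc(C)cc2C)cccc1O[C@H](C)C(=O)Nc1c(C)cc(C)cc1C | starting material
9 | oleic acid, (9Z)-octadec-9-enoic acid | CCCCCCCC/C=C\CCCCCCCC(=O)O | starting material
10 | {2,6-bis[(1R)-1-(mesitylcarbamoyl)ethoxy]phenyl}iodanediyl diacetate | CC(=O)OI(OC(C)=O)c1c(O[C@H](C)C(=O)Nc2c(C)cc(C)cc2C)cccc1O[C@H](C)C(=O)Nc1c(C)cc(C)cc1C | intermediate (not isolated)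
11 | {2,6-bis[(1R)-1-(mesitylcarbamoyl)ethoxy]phenyl}iodanediyl di[(9Z)-octadec-9-enoate] | CCCCCCCC/C=C\CCCCCCCC(=O)OI(OC(=O)CCCCCCC/C=C\CCCCCCCC)c1c(O[C@H](C)C(=O)Nc2c(C)cc(C)cc2C)cccc1O[C@H](C)C(=O)Nc1c(C)cc(C)cc1C | intermediate
12 | {[(3R)-3,7-dimethyl-6-oxo-3,4-dihydro-6H-isochromen-8-yl]oxy}[(9Z)-octadec-9-enoyloxy]{2,6-bis[(1R)-1-(mesitylcarbamoyl)ethoxy]phenyl}iodane | CC1=C(OI(OC(=O)CCCCCCC/C=C\CCCCCCCC)c2c(O[C@H](C)C(=O)Nc3c(C)cc(C)cc3C)cccc2O[C@H](C)C(=O)Nc2c(C)cc(C)cc2C)C2=CO[C@H](C)CC2=CC1=O | intermediate (not isolated)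
13 | (3R,7R)-3,7-dimethyl-6,8-dioxo-3,4,7,8-tetrahydro-6H-isochromen-7-yl (9Z)-octadec-9-enoate (CNP0252548.1) | CCCCCCCC/C=C\CCCCCCCC(=O)O[C@]1(C)C(=O)C=C2C[C@@H](C)OC=C2C1=O | target

## Step count and risks

Total steps: 5. Longest linear sequence: 4 (steps 1, 2, 3, 5); step 4 is a one-step side arm.

Steps most likely to fail:

Step 5 (the proposed acyloxy transfer; risks are poor face selectivity or reaction elsewhere on the quinone methide). The fallback uses known chemistry and sets out from 7. Hydroxylative dearomatisation with IBX (cat. Bu4NI, ClCH2CH2Cl/TFA, rt, aqueous work-up), as used for azaphilones, gives the tertiary alcohol as both C7 epimers: (3R,7R)-7-hydroxy-3,7-dimethyl-3,4-dihydro-6H-isochromene-6,8(7H)-dione F1 and its (3R,7S)-epimer F2. Because C3 is fixed these are diastereomers and are separated on silica, with the configuration assigned by ECD or X-ray. F1 is then esterified with oleoyl chloride (Et3N, DMAP, CH2Cl2, 0 °C), which comes back to the route at 13.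

Step 4 (the chiral dioleate reagent has not been made; risks are incomplete ligand exchange or decomposition of the oily reagent). The fallback sets out from 9. Oleic acid is exchanged onto commercial PhI(OAc)2 (PhCl, 40 °C, reduced pressure) to give the achiral phenyliodanediyl di[(9Z)-octadec-9-enoate] F3. F3 is used in step 5 in place of 11 and gives 13 together with the (3R,7S)-oleate epimer F4; the two diastereomers are separated by chromatography, so this comes back to the route at 13 with separation in place of reagent control.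

Step 3 (the quinone methide may hydrate, stop at the ethoxy acetal or self-condense on concentration). The fallback sets out from 5. An oxa-Pictet–Spengler closure with paraformaldehyde (TsOH cat., dioxane, 60 °C) gives the stable (3R)-3,7-dimethyl-3,4-dihydro-1H-isochromene-6,8-diol F5. F5 is dehydrogenated at the benzylic ether carbon with DDQ (1.05 equiv, CH2Cl2, 0 °C) just before use, which comes back to the route at 7.

Further compounds
F1 | step 5 | (3R,7R)-7-hydroxy-3,7-dimethyl-3,4-dihydro-6H-isochromene-6,8(7H)-dione | O[C@]1(C)C(=O)C=C2C[C@@H](C)OC=C2C1=O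
F2 | step 5 | (3R,7S)-7-hydroxy-3,7-dimethyl-3,4-dihydro-6H-isochromene-6,8(7H)-dione | O[C@@]1(C)C(=O)C=C2C[C@@H](C)OC=C2C1=O
F3 | step 4 | phenyliodanediyl di[(9Z)-octadec-9-enoate] | CCCCCCCC/C=C\CCCCCCCC(=O)OI(OC(=O)CCCCCCC/C=C\CCCCCCCC)c1ccccc1
F4 | step 4 | (3R,7S)-3,7-dimethyl-6,8-dioxo-3,4,7,8-tetrahydro-6H-isochromen-7-yl (9Z)-octadec-9-enoate | CCCCCCCC/C=C\CCCCCCCC(=O)O[C@@]1(C)C(=O)C=C2C[C@@H](C)OC=C2C1=O
F5 | step 3 | (3R)-3,7-dimethyl-3,4-dihydro-1H-isochromene-6,8-diol | C[C@@H]1Cc2cc(O)c(C)c(O)c2CO1
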